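The route rests on cutting ring A from ring B (numbering: C1 ketone next to C2(Cl)(CH3), C3 carbinol, C4 ketone). The resorcinol ring (C4a, C5–C8, C8a; hydroxyls on C6 and C8, the C8 hydroxyl peri to the C1 ketone) is fused to the C1/C4 dione exactly as a 1,3-dioxygenated diene leaves it after adding across C4a=C8a of an ene-dione. One Diels–Alder/aromatization step therefore forms C4a–C5 and C8–C8a and closes ring A, bromine on C8a fixing the orientation. The dienophile is a monocyclic (5S,6R)-2-bromocyclohex-2-ene-1,4-dione already holding both quaternary centres; it comes from hydroxylative dearomatization of a bromophenol brominated before the polyene chain is attached.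

Key step: step 13

Remark: in this numbering the target is (2R,3S), with Cl trans to the C3 hydroxyl and the C2 methyl trans to the side chain. The route is written for whichever antipode of the chiral iodane gives the drawn sense of induction in step 8.
Abbreviation: "C15 chain" = (4E)-5,9-dimethyl-2-(propan-2-ylidene)deca-4,8-dien-1-yl.

Step 1
Reactants: 1 2,5-dimethoxybenzaldehyde
Product: 5 3,6-dimethoxy-2-methylbenzaldehyde, via α-amino alkoxide 2 (not isolated), via ortho-lithiated alkoxide 3 (not isolated), via C-methylated alkoxide 4 (not isolated)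
Conditions: LiN(Me)CH2CH2NMe2 (from the amine and n-BuLi), THF, −20 °C; n-BuLi (3 equiv), −20 °C; MeI, −78 °C → rt; aq. NH4Cl
Reagents that add atoms: iodomethane, CI
Why: Directed ortho-metalation: the lithium α-amino alkoxide formed in situ masks the aldehyde and, together with the neighbouring methoxy group, directs lithiation to C6, the only position ortho to the masked formyl group, so methylation should give the contiguous CHO/CH3/OCH3 array.

Step 2
Reactants: 5 3,6-dimethoxy-2-methylbenzaldehyde
Product: 6 6-hydroxy-3-methoxy-2-methylbenzaldehyde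
Conditions: BCl3 (1.2 equiv), CH2Cl2, −78 → 0 °C; H2O
Reagents that add atoms: none
Why: Chelation-controlled ether cleavage: BCl3 bound to the formyl oxygen removes only the methyl ether ortho to it, which frees the oxygen next to the future benzylic carbon and leaves the other oxygen as its methyl ether.

Step 3
Reactants: 6 6-hydroxy-3-methoxy-2-methylbenzaldehyde
Product: 7 2-(hydroxymethyl)-4-methoxy-3-methylphenol
Conditions: NaBH4, MeOH–THF, 0 °C
Reagents that add atoms: none
Why: Borohydride reduction of the aldehyde to the salicyl alcohol; no other group is reducible.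

Step 4
Reactants: 7 2-(hydroxymethyl)-4-methoxy-3-methylphenol
Product: 8 tert-butyl 2-(hydroxymethyl)-4-methoxy-3-methylphenyl carbonate
Conditions: Boc2O (1.05 equiv), i-Pr2NEt, DMAP (cat.), CH2Cl2, 0 °C
Reagents that add atoms: di-tert-butyl dicarbonate, CC(C)(C)OC(=O)OC(=O)OC(C)(C)C
Why: Chemoselective O-acylation of the phenol (far more acidic than the benzylic alcohol) should give the ortho-(tert-butoxycarbonyloxy)benzyl alcohol, which is the ortho-quinone methide precursor for step 7 and at the same time switches off this oxygen as a directing group.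

Step 5
Reactants: 8 tert-butyl 2-(hydroxymethyl)-4-methoxy-3-methylphenyl carbonate
Product: 9 tert-butyl 5-bromo-2-(hydroxymethyl)-4-methoxy-3-methylphenyl carbonate
Conditions: NBS (1.05 equiv), MeCN, 0 °C → rt, dark
Reagents that add atoms: N-bromosuccinimide, BrN1C(=O)CCC1=O
Why: Electrophilic aromatic bromination: the methoxy group is the only strong activator, its para position is occupied and its single free ortho position (C5) should be brominated, so the halogen is in place before any alkene is present and no positive bromine ever meets the polyene chain.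

Step 6
Reactants: 10 1,1-dibromo-2-methylprop-1-ene; 11 geranyl bromide
Product: 13 (5E)-3-bromo-2,6,10-trimethylundeca-2,5,9-triene, via bromoalkenyllithium carbenoid 12 (not isolated)
Conditions: n-BuLi (1.0 equiv), THF–Et2O–pentane (4:1:1), −110 °C; then 11, −110 → −78 °C
Reagents that add atoms: none
Why: Bromine–lithium exchange gives an α-bromoalkenyllithium that is persistent below −100 °C (no β-hydrogen or aryl group can migrate) and is alkylated by SN2 attack at the primary allylic carbon of 11 with retention of the E alkene; both β-substituents are methyl, so no new alkene geometry has to be controlled.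

Step 7
Reactants: 13 (5E)-3-bromo-2,6,10-trimethylundeca-2,5,9-triene; 9 tert-butyl 5-bromo-2-(hydroxymethyl)-4-methoxy-3-methylphenyl carbonate
Product: 16 5-bromo-2-(C15 chain)-4-methoxy-3-methylphenol, via alkenyl Grignard reagent 14 (not isolated), via ortho-quinone methide 15 (not isolated)
Conditions: 13, Mg (I2-activated), THF, 45 °C; then 9 (0.45 equiv), THF, −78 °C → rt; aq. NH4Cl
Reagents that add atoms: none
Why: Ortho-quinone methide generation and 1,4-addition: one equivalent of 14 deprotonates the benzylic alcohol, the alkoxide takes over the carbonate and the phenoxide expels tert-butyl carbonate to give 15, whose exocyclic CH2 is attacked by the second equivalent; the aryl bromide is inert to a Grignard reagent at these temperatures and the phenol next to the new chain is set free without any selective protection.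

Step 8
Reactants: 16 5-bromo-2-(C15 chain)-4-methoxy-3-methylphenol
Product: 17 (6R)-3-bromo-6-(C15 chain)-6-hydroxy-4-methoxy-5-methylcyclohexa-2,4-dien-1-one
Conditions: 3,3'-diiodyl-2,2'-dimethoxy-1,1'-binaphthyl (1.1 equiv, enantiomer giving 6R), CH2Cl2, −40 → 0 °C; aq. NaHCO3
Reagents that add atoms: 3,3'-diiodyl-2,2'-dimethoxy-1,1'-binaphthyl (oxygen donor), COc1c(I(=O)=O)cc2ccccc2c1-c1c(OC)c(I(=O)=O)cc2ccccc12
Why: Hydroxylative phenol dearomatization: the phenol binds pentavalent iodine and oxygen is delivered intramolecularly to the alkylated ortho carbon C2 (the other ortho carbon is unsubstituted and flanked by bromine), the C2-symmetric biaryl selecting one face to set the (6R) carbinol centre; the reagent does not epoxidize isolated alkenes, and the para-methoxy group should leave a stable methyl dienol ether.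

Step 9
Reactants: 17 (6R)-3-bromo-6-(C15 chain)-6-hydroxy-4-methoxy-5-methylcyclohexa-2,4-dien-1-one
Product: 18 (6R)-3-bromo-6-(C15 chain)-4-methoxy-5-methyl-6-(triethylsilyloxy)cyclohexa-2,4-dien-1-one
Conditions: Et3SiOTf, 2,6-lutidine, CH2Cl2, −78 °C
Reagents that add atoms: triethylsilyl trifluoromethanesulfonate, CC[Si](CC)(CC)OS(=O)(=O)C(F)(F)F
Why: Silylation of the tertiary alcohol with a silyl triflate; the triethylsilyl ether (chosen over trimethylsilyl because it should survive the aqueous chlorination and chromatography yet still fall to HF·pyridine) removes the hydrogen-bonding hydroxyl group and becomes the large group on C6 for step 10.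

Step 10
Reactants: 18 (6R)-3-bromo-6-(C15 chain)-4-methoxy-5-methyl-6-(triethylsilyloxy)cyclohexa-2,4-dien-1-one
Product: 19 (5S,6R)-2-bromo-6-chloro-5-(C15 chain)-6-methyl-5-(triethylsilyloxy)cyclohex-2-ene-1,4-dione
Conditions: NCS (1.05 equiv), MeCN–H2O (20:1), pH 7 buffer (NaH2PO4/Na2HPO4), −10 → 0 °C
Reagents that add atoms: N-chlorosuccinimide, ClN1C(=O)CCC1=O; water, O
Why: Electrophilic α-chlorination of an enol ether: NCS should attack C5 of 18, the terminal enol-ether carbon and the most nucleophilic alkene carbon in the molecule, water then adds to the oxocarbenium ion and methanol is lost to unveil the ketone, and 1,2-induction by the adjacent centre is counted on to bring chlorine in anti to the bulky triethylsilyloxy group (Cl trans to O, methyl trans to the chain), which is the least secure selectivity of the route.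

Step 11
Reactants: 20 methyl acetoacetate
Product: 21 methyl 3-(trimethylsilyloxy)but-2-enoate
Conditions: Me3SiCl, Et3N, hexane, rt
Reagents that add atoms: chlorotrimethylsilane, C[Si](C)(C)Cl
Why: O-silylation of the β-keto ester under soft enolization; the alkene geometry is of no consequence.

Step 12
Reactants: 21 methyl 3-(trimethylsilyloxy)but-2-enoate
Product: 23 1-methoxy-1,3-bis(trimethylsilyloxy)buta-1,3-diene, via lithium dienolate 22 (not isolated)
Conditions: LiN(i-Pr)2, THF, −78 °C; Me3SiCl, −78 °C → rt
Reagents that add atoms: chlorotrimethylsilane, C[Si](C)(C)Cl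
Why: γ-Deprotonation gives the extended ester dienolate, which is silylated on oxygen to the electron-rich ketene-acetal diene; it is distilled and used fresh.

Step 13
Reactants: 19 (5S,6R)-2-bromo-6-chloro-5-(C15 chain)-6-methyl-5-(triethylsilyloxy)cyclohex-2-ene-1,4-dione; 23 1-methoxy-1,3-bis(trimethylsilyloxy)buta-1,3-diene
Product: 26 (2R,3S)-2-chloro-3,6,8-trihydroxy-2-methyl-3-(C15 chain)-2,3-dihydronaphthalene-1,4-dione (CNP0351608.1), via bromo cycloadduct 24 (not isolated), via silylated naphthalenedione 25 (not isolated)
Conditions: 23 (2.5 equiv), CH2Cl2, −40 °C → rt; pyridine, rt; then HF·pyridine, THF, 0 °C → rt; pH 6 work-up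
Reagents that add atoms: none
Why: The electron-rich ketene-acetal diene adds across the doubly carbonyl-activated C2=C3 bond of 19 in a charge-controlled [4+2] cycloaddition whose two bonds form unequally, the CH2 terminus bonding first to the hydrogen-bearing C3 (future C4a) and the acetal carbon then to the brominated C2 (future C8a), to give 24. The closest known reaction type is the Diels–Alder reaction of 1-methoxy-1,3-bis(trimethylsilyloxy)butadiene and related oxygenated dienes with 2-bromo-1,4-quinones followed by aromatization to a resorcinol-type ring. Ring A (six-membered, carbocyclic) is closed by this intermolecular cycloaddition through the C4a–C5 and C8–C8a bonds and is then aromatized: pyridine removes HBr (the C4a hydrogen is acidified by the C4 carbonyl), methoxytrimethylsilane leaves from C8 and enolization gives resorcinol 25, after which HF·pyridine cleaves the aryl and tertiary silyl ethers. No stereocentre is created, since the three transient sp3 centres of 24 vanish on aromatization, and the quaternary C2 and C3 can neither epimerize nor eliminate, the silyl group on the tertiary oxygen also keeping the chlorohydrin from closing to an epoxide before the acidic desilylation. The step needs regioselectivity (C8 hydroxyl peri to the C1 ketone), which the bromine on the carbon next to that ketone secures, and chemoselectivity, which follows from the ene-dione being far more electron-poor than the tri- and tetrasubstituted side-chain alkenes.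

Compound list
1 | 2,5-dimethoxybenzaldehyde | COc1ccc(OC)c(C=O)c1 | starting material
2 | lithium (2,5-dimethoxyphenyl){[2-(dimethylamino)ethyl](methyl)amino}methanolate (racemic at the aminal carbon) | COc1ccc(OC)c(C(O[Li])N(C)CCN(C)C)c1 | intermediate
3 | 6-lithio derivative of 2 | COc1ccc(OC)c(C(O[Li])N(C)CCN(C)C)c1[Li] | intermediate
4 | 6-methyl derivative of 2 | COc1ccc(OC)c(C(O[Li])N(C)CCN(C)C)c1C | intermediate
5 | 3,6-dimethoxy-2-methylbenzaldehyde | COc1ccc(OC)c(C=O)c1C | intermediate
6 | 6-hydroxy-3-methoxy-2-methylbenzaldehyde | COc1ccc(O)c(C=O)c1C | intermediate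
7 | 2-(hydroxymethyl)-4-methoxy-3-methylphenol | COc1ccc(O)c(CO)c1C | intermediate
8 | tert-butyl 2-(hydroxymethyl)-4-methoxy-3-methylphenyl carbonate | COc1ccc(OC(=O)OC(C)(C)C)c(CO)c1C | intermediate
9 | tert-butyl 5-bromo-2-(hydroxymethyl)-4-methoxy-3-methylphenyl carbonate | COc1c(Br)cc(OC(=O)OC(C)(C)C)c(CO)c1C | intermediate
10 | 1,1-dibromo-2-methylprop-1-ene | CC(C)=C(Br)Br | starting material
11 | geranyl bromide, (2E)-1-bromo-3,7-dimethylocta-2,6-diene | CC(C)=CCC/C(C)=C/CBr | starting material
12 | (1-bromo-2-methylprop-1-en-1-yl)lithium | CC(C)=C([Li])Br | intermediate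
13 | (5E)-3-bromo-2,6,10-trimethylundeca-2,5,9-triene | CC(C)=CCC/C(C)=C/CC(Br)=C(C)C | intermediate
14 | [(5E)-2,6,10-trimethylundeca-2,5,9-trien-3-yl]magnesium bromide | CC(C)=CCC/C(C)=C/CC([Mg]Br)=C(C)C | intermediate
15 | 3-bromo-4-methoxy-5-methyl-6-methylidenecyclohexa-2,4-dien-1-one | C=C1C(C)=C(OC)C(Br)=CC1=O | intermediate
16 | 5-bromo-2-[(4E)-5,9-dimethyl-2-(propan-2-ylidene)deca-4,8-dien-1-yl]-4-methoxy-3-methylphenol | CC(C)=CCC/C(C)=C/CC(Cc1c(O)cc(Br)c(OC)c1C)=C(C)C | intermediate
17 | (6R)-3-bromo-6-[(4E)-5,9-dimethyl-2-(propan-2-ylidene)deca-4,8-dien-1-yl]-6-hydroxy-4-methoxy-5-methylcyclohexa-2,4-dien-1-one | CC(C)=CCC/C(C)=C/CC(C[C@]1(O)C(=O)C=C(Br)C(OC)=C1C)=C(C)C | intermediate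
18 | (6R)-3-bromo-6-[(4E)-5,9-dimethyl-2-(propan-2-ylidene)deca-4,8-dien-1-yl]-4-methoxy-5-methyl-6-(triethylsilyloxy)cyclohexa-2,4-dien-1-one | CC(C)=CCC/C(C)=C/CC(C[C@]1(O[Si](CC)(CC)CC)C(=O)C=C(Br)C(OC)=C1C)=C(C)C | intermediate
19 | (5S,6R)-2-bromo-6-chloro-5-[(4E)-5,9-dimethyl-2-(propan-2-ylidene)deca-4,8-dien-1-yl]-6-methyl-5-(triethylsilyloxy)cyclohex-2-ene-1,4-dione (key-step precursor) | CC(C)=CCC/C(C)=C/CC(C[C@]1(O[Si](CC)(CC)CC)C(=O)C=C(Br)C(=O)[C@]1(C)Cl)=C(C)C | intermediate
20 | methyl acetoacetate | COC(=O)CC(C)=O | starting material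
21 | methyl 3-(trimethylsilyloxy)but-2-enoate (E/Z mixture) | COC(=O)C=C(C)O[Si](C)(C)C | intermediate
22 | lithium 1-methoxy-3-(trimethylsilyloxy)buta-1,3-dien-1-olate | C=C(O[Si](C)(C)C)C=C(OC)O[Li] | intermediate
23 | 1-methoxy-1,3-bis(trimethylsilyloxy)buta-1,3-diene | C=C(O[Si](C)(C)C)C=C(OC)O[Si](C)(C)C | intermediate
24 | (2R,3S)-8a-bromo-2-chloro-8-methoxy-2-methyl-3-(C15 chain)-3-(triethylsilyloxy)-6,8-bis(trimethylsilyloxy)-2,3,4a,5,8,8a-hexahydronaphthalene-1,4-dione (mixture at the transient centres C4a, C8, C8a) | CC(C)=CCC/C(C)=C/CC(C[C@]1(O[Si](CC)(CC)CC)C(=O)C2CC(O[Si](C)(C)C)=CC(OC)(O[Si](C)(C)C)C2(Br)C(=O)[C@]1(C)Cl)=C(C)C | intermediate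
25 | (2R,3S)-2-chloro-8-hydroxy-2-methyl-3-(C15 chain)-3-(triethylsilyloxy)-6-(trimethylsilyloxy)-2,3-dihydronaphthalene-1,4-dione | CC(C)=CCC/C(C)=C/CC(C[C@]1(O[Si](CC)(CC)CC)C(=O)c2cc(O[Si](C)(C)C)cc(O)c2C(=O)[C@]1(C)Cl)=C(C)C | intermediate
26 | (2R,3S)-2-chloro-3,6,8-trihydroxy-2-methyl-3-[(4E)-5,9-dimethyl-2-(propan-2-ylidene)deca-4,8-dien-1-yl]-2,3-dihydronaphthalene-1,4-dione, CNP0351608.1 | CC(C)=CCC/C(C)=C/CC(C[C@]1(O)C(=O)c2cc(O)cc(O)c2C(=O)[C@]1(C)Cl)=C(C)C | target

Total step count: 13
Longest linear sequence: 10 steps (1, 2, 3, 4, 5, 7, 8, 9, 10, 13)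

The three steps most likely to fail

Facial selectivity of the chlorination in step 10. What may go wrong is weak or inverted facial discrimination, with positive chlorine entering syn to the silyloxy group, and to a lesser degree attack of positive chlorine on the side-chain alkenes. The fallback for step 10 sets out from 18, gives up the reliance on 1,2-induction and obtains the required diastereomer by separation. Chlorination with NCS in buffered MeCN–H2O is run to full conversion. Chromatography on silica gel (preparative HPLC if needed) then separates 19 from its C6 epimer, (5S,6S)-2-bromo-6-chloro-5-(C15 chain)-6-methyl-5-(triethylsilyloxy)cyclohex-2-ene-1,4-dione F1. The two are diastereomers that differ in the orientation of the C–Cl dipole relative to the silyloxy group, so adsorption chromatography should resolve them. F1 is discarded and the route is rejoined at 19.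

Enantiofacial selectivity of the dearomatization in step 8. What may go wrong is poor enantiofacial discrimination by the chiral iodane, together with competing oxygenation of the unsubstituted ortho carbon or over-oxidation. The fallback for step 8 sets out from 16 and gives up asymmetric induction. Stabilised 2-iodoxybenzoic acid (its blend with benzoic and isophthalic acids; THF, rt) should give racemic 3-bromo-6-(C15 chain)-6-hydroxy-4-methoxy-5-methylcyclohexa-2,4-dien-1-one F2. Preparative chromatography of F2 on a chiral stationary phase then separates 17 from its enantiomer, (6S)-3-bromo-6-(C15 chain)-6-hydroxy-4-methoxy-5-methylcyclohexa-2,4-dien-1-one F3, which is discarded. The route is rejoined at 17.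

Ring closure and aromatization in step 13. What may go wrong is stalling at an open-chain conjugate adduct, or incomplete closure and aromatization, because the ene-dione is flanked by two quaternary carbons. The fallback for step 13 sets out from 19 and 23 and makes the same two bonds one after the other. Uncatalysed Mukaiyama–Michael addition of the CH2 terminus of 23 to C3 of 19 (CH2Cl2, −78 °C), then Et3N and aqueous citric acid to remove HBr and the trimethylsilyl groups, should give methyl 4-[(4R,5S)-4-chloro-5-(C15 chain)-4-methyl-3,6-dioxo-5-(triethylsilyloxy)cyclohex-1-en-1-yl]-3-oxobutanoate F4. Cs2CO3 in MeCN at 0 °C then closes ring A by a Dieckmann-type C-acylation, in which the vinylogous enolate carbon next to the C1 ketone attacks the ester. Tautomerization gives (2R,3S)-2-chloro-6,8-dihydroxy-2-methyl-3-(C15 chain)-3-(triethylsilyloxy)-2,3-dihydronaphthalene-1,4-dione F5. HF·pyridine in THF removes the silyl ether from F5 and the route is rejoined at 26.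

Further compounds
F1 | step 10 | (5S,6S)-2-bromo-6-chloro-5-[(4E)-5,9-dimethyl-2-(propan-2-ylidene)deca-4,8-dien-1-yl]-6-methyl-5-(triethylsilyloxy)cyclohex-2-ene-1,4-dione | CC(C)=CCC/C(C)=C/CC(C[C@]1(O[Si](CC)(CC)CC)C(=O)C=C(Br)C(=O)[C@@]1(C)Cl)=C(C)C
F2 | step 8 | racemic 3-bromo-6-[(4E)-5,9-dimethyl-2-(propan-2-ylidene)deca-4,8-dien-1-yl]-6-hydroxy-4-methoxy-5-methylcyclohexa-2,4-dien-1-one | CC(C)=CCC/C(C)=C/CC(CC1(O)C(=O)C=C(Br)C(OC)=C1C)=C(C)C
F3 | step 8 | (6S)-3-bromo-6-[(4E)-5,9-dimethyl-2-(propan-2-ylidene)deca-4,8-dien-1-yl]-6-hydroxy-4-methoxy-5-methylcyclohexa-2,4-dien-1-one | CC(C)=CCC/C(C)=C/CC(C[C@@]1(O)C(=O)C=C(Br)C(OC)=C1C)=C(C)C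
F4 | step 13 | methyl 4-[(4R,5S)-4-chloro-5-[(4E)-5,9-dimethyl-2-(propan-2-ylidene)deca-4,8-dien-1-yl]-4-methyl-3,6-dioxo-5-(triethylsilyloxy)cyclohex-1-en-1-yl]-3-oxobutanoate | CC(C)=CCC/C(C)=C/CC(C[C@]1(O[Si](CC)(CC)CC)C(=O)C(CC(=O)CC(=O)OC)=CC(=O)[C@]1(C)Cl)=C(C)C
F5 | step 13 | (2R,3S)-2-chloro-6,8-dihydroxy-2-methyl-3-[(4E)-5,9-dimethyl-2-(propan-2-ylidene)deca-4,8-dien-1-yl]-3-(triethylsilyloxy)-2,3-dihydronaphthalene-1,4-dione | CC(C)=CCC/C(C)=C/CC(C[C@]1(O[Si](CC)(CC)CC)C(=O)c2cc(O)cc(O)c2C(=O)[C@]1(C)Cl)=C(C)C
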